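**Plan**

Chain numbering used below: C1 = lactone carbonyl, C5 = lactone CH–O, C6 = carbinol, C7 and C10 = oxolane CH–O carbons, C8 and C9 = oxolane CH2 groups, C11 = ester-bearing CH, C12 = methyl.

1. Retrosynthesis cuts the coumarate ester C–O bond at C11, the lactone C1–O bond (back to a Z-enoate held open by a C5/C6 acetonide) and, as the strategic cut, the oxolane at its C8–C9 bond and its O–C10 bond together.
2. Enabling feature: the ring oxygen and C8 both sit on C7, so O–C7–C8 is a terminal epoxide in disguise. C10 carries the two-carbon branch C11–C12, so C9–C12 is buta-1,3-diene; a C8 radical adding at C9 leaves an allyl unit whose C10 end takes the C7 oxygen.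
3. Forward: D-galactal supplies C3–C8 (acetonide, hydration, alkyne homologation for C2, epoxide). The epoxide–diene [3+2] annulation closes the oxolane first. C1 follows by acetylide carboxylation, the vinyl group becomes the C11 carbinol, the arylpropiolate is attached, both alkynes are semi-hydrogenated, and acid closes the dihydropyranone last.
4. Stereochemistry: C5, C6 and C7 are C3, C4 and C5 of D-galactal; C10 comes from ligand-controlled anti attack on a π-allylpalladium unit; C11 from a Corey–Bakshi–Shibata reduction; both Z alkenes from syn addition of H2 to alkynes.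

Key step: step 5

Remark on the chemistry: one of the two ligand enantiomers in step 5 is assumed to be matched for 2,5-cis closure on the 7R substrate; this rests on analogy only, and whichever proves cis-selective is the one to use.

**Route**

Step 1
Reactants: 1 D-galactal
Product: 2 3,4-O-isopropylidene-D-galactal
Conditions: 2,2-dimethoxypropane, PPTS (cat.), acetone, rt
Reagents that add atoms: 2,2-dimethoxypropane, COC(C)(C)OC
Why: Acid-catalysed transacetalisation (acetonide formation) under thermodynamic control should place the isopropylidene group on the cis-3,4-diol as a cis-fused dioxolane rather than on the 4,6-diol, the mild pyridinium acid sparing the enol ether; no stereocenter is formed.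

Step 2
Reactants: 2 3,4-O-isopropylidene-D-galactal
Product: 3 2-deoxy-3,4-O-isopropylidene-D-lyxo-hexopyranose (anomeric mixture)
Conditions: PPh3·HBr (5 mol %), THF/H2O (4:1), rt
Reagents that add atoms: water, O
Why: Acid-catalysed hydration of the glycal enol ether (protonation at C-2, capture of the oxocarbenium ion by water) should give the 2-deoxy lactol, whose new anomeric center is lost in the next step, while the large excess of water keeps the free 6-hydroxyl from ending as a 1,6-anhydro acetal.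

Step 3
Reactants: 3 2-deoxy-3,4-O-isopropylidene-D-lyxo-hexopyranose
Product: 4 (1R)-1-[(4S,5R)-2,2-dimethyl-5-(prop-2-yn-1-yl)-1,3-dioxolan-4-yl]ethane-1,2-diol
Conditions: dimethyl (1-diazo-2-oxopropyl)phosphonate, K2CO3, MeOH, 0 °C → rt
Reagents that add atoms: dimethyl (1-diazo-2-oxopropyl)phosphonate, CC(=O)C(=[N+]=[N-])P(=O)(OC)OC
Why: Seyferth–Gilbert homologation in its Ohira–Bestmann form acts on the open-chain aldehyde form of the lactol, which frees the C7 hydroxyl and turns the anomeric carbon into the alkyne that becomes C2–C3 of the lactone, the three stereocenters being untouched.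

Step 4
Reactants: 4 (1R)-1-[(4S,5R)-2,2-dimethyl-5-(prop-2-yn-1-yl)-1,3-dioxolan-4-yl]ethane-1,2-diol
Product: 6 (4R,5R)-2,2-dimethyl-4-[(2R)-oxiran-2-yl]-5-(prop-2-yn-1-yl)-1,3-dioxolane, via primary tosylate 5 (not isolated)
Conditions: TsCl, Et3N, Bu2SnO (2 mol %), CH2Cl2, 0 °C → rt; then K2CO3, MeOH, rt
Reagents that add atoms: none
Why: Tin-acetal-catalysed sulfonylation is selective for the primary hydroxyl of a terminal 1,2-diol, and the secondary alkoxide then closes the epoxide by intramolecular Williamson displacement at the primary carbon, so the configuration at C7 is retained.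

Step 5
Reactants: 6 (4R,5R)-2,2-dimethyl-4-[(2R)-oxiran-2-yl]-5-(prop-2-yn-1-yl)-1,3-dioxolane; 7 buta-1,3-diene
Product: 9 (2R,5S)-2-[(4S,5R)-2,2-dimethyl-5-(prop-2-yn-1-yl)-1,3-dioxolan-4-yl]-5-ethenyloxolane, via lithium iodo alkoxide 8 (not isolated)
Conditions: Pd2(dba)3 (2.5 mol %), trans-N,N'-bis[2-(diphenylphosphanyl)benzoyl]cyclohexane-1,2-diamine (7.5 mol %, the enantiomer that delivers 10S), LiI (50 mol %), 7 (10 equiv, 2 M in THF), THF, 450 nm LEDs, 25 °C, sealed tube
Reagents that add atoms: none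
Why: Proposed new method: LiI opens the epoxide of 6 at its unsubstituted carbon (SN2) to the iodo alkoxide 8; photoexcited zerovalent palladium abstracts the iodine atom, the primary C8 radical adds to a terminal carbon of butadiene (C8–C9 bond), the allyl radical recombines with monovalent palladium to a π-allylpalladium unit, and the lithium alkoxide attacks its substituted terminus anti to the metal (O–C10 bond), returning zerovalent palladium and LiI, so that the whole is a redox-neutral, atom-economical formal [3+2] cycloaddition of an epoxide with a diene. The closest known reaction types are the visible-light palladium-catalysed radical carbofunctionalisation of 1,3-dienes with alkyl iodides (radical Heck and allylic substitution in relay), the iodide-cocatalysed opening of terminal epoxides at the less hindered carbon used to feed radical couplings, and the Tsuji–Trost-type asymmetric allylic cycloetherification that gives 2-vinyl oxolanes. The oxolane closes by 5-exo attack of the alkoxide on the allyl unit, the seven-membered alternative at the far terminus being disfavoured. C7 keeps the configuration of the epoxide because its C–O bond is never broken, and the new C10 stereocenter is set under catalyst control by the chiral bisphosphine on the rapidly equilibrating (π–σ–π) allylpalladium diastereomers, chosen to give the 2,5-cis ring. The step needs regioselective iodide opening (secured by the monosubstituted epoxide), capture of the radical by the diene ahead of 6-exo-dig attack on the pendant alkyne (secured by the large excess of the far more reactive diene) and branched rather than linear C–O closure (secured by ring size).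

Step 6
Reactants: 9 (2R,5S)-2-[(4S,5R)-2,2-dimethyl-5-(prop-2-yn-1-yl)-1,3-dioxolan-4-yl]-5-ethenyloxolane
Product: 11 methyl 4-[(4R,5S)-5-[(2R,5S)-5-ethenyloxolan-2-yl]-2,2-dimethyl-1,3-dioxolan-4-yl]but-2-ynoate, via lithium acetylide 10 (not isolated)
Conditions: n-BuLi, THF, −78 °C; then ClCO2Me, −78 → 0 °C
Reagents that add atoms: methyl chloroformate, COC(=O)Cl
Why: Deprotonation of the terminal alkyne and C-acylation of the lithium acetylide by the chloroformate (acetylide carboxylation) installs C1, no other site being acidic enough to compete at −78 °C.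

Step 7
Reactants: 11 methyl 4-[(4R,5S)-5-[(2R,5S)-5-ethenyloxolan-2-yl]-2,2-dimethyl-1,3-dioxolan-4-yl]but-2-ynoate
Product: 12 methyl 4-[(4R,5S)-5-[(2R,5S)-5-acetyloxolan-2-yl]-2,2-dimethyl-1,3-dioxolan-4-yl]but-2-ynoate
Conditions: PdCl2(quinox) (5 mol %; quinox = 2-(4,5-dihydro-1,3-oxazol-2-yl)quinoline), AgSbF6 (12 mol %), aq. t-BuOOH, CH2Cl2, 0 °C → rt
Reagents that add atoms: tert-butyl hydroperoxide, CC(C)(C)OO
Why: Wacker-type oxidation with t-BuOOH and a cationic quinoline–oxazoline complex of divalent palladium should give the methyl ketone from the allylic ether with Markovnikov selectivity, the electron-poor internal alkyne and the stereocenter next to the new ketone being left alone in the near-neutral medium.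

Step 8
Reactants: 12 methyl 4-[(4R,5S)-5-[(2R,5S)-5-acetyloxolan-2-yl]-2,2-dimethyl-1,3-dioxolan-4-yl]but-2-ynoate
Product: 13 methyl 4-[(4R,5S)-5-[(2R,5S)-5-[(1S)-1-hydroxyethyl]oxolan-2-yl]-2,2-dimethyl-1,3-dioxolan-4-yl]but-2-ynoate
Conditions: (R)-2-methyl-CBS-oxazaborolidine (20 mol %), catecholborane, toluene/CH2Cl2, −78 °C
Reagents that add atoms: none
Why: Corey–Bakshi–Shibata reduction under reagent control (R catalyst, oxolanyl as the large group) should deliver hydride to the face that gives the 11S carbinol, the same sense as the Felkin–Anh preference of the alpha-alkoxy ketone, and catecholborane at −78 °C should not touch the ynoate.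

Step 9
Reactants: 14 4-iodophenol
Product: 15 1-iodo-4-(methoxymethoxy)benzene
Conditions: MeOCH2Cl, i-Pr2NEt, CH2Cl2, 0 °C → rt
Reagents that add atoms: chloromethyl methyl ether, COCCl
Why: Williamson-type O-alkylation of the phenol gives the methoxymethyl ether, an acetal that survives the later basic and reductive steps and is removed in the final acid step.

Step 10
Reactants: 15 1-iodo-4-(methoxymethoxy)benzene; 16 propiolic acid
Product: 17 3-[4-(methoxymethoxy)phenyl]prop-2-ynoic acid
Conditions: Pd(PPh3)2Cl2 (5 mol %), 1,4-bis(diphenylphosphino)butane (10 mol %), DBU (2.2 equiv), DMSO, 30 °C; cold aq. citric acid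
Reagents that add atoms: none
Why: Copper-free Sonogashira coupling of the aryl iodide with propiolic acid as its carboxylate salt gives the arylpropiolic acid directly, the low temperature avoiding decarboxylation.

Step 11
Reactants: 13 methyl 4-[(4R,5S)-5-[(2R,5S)-5-[(1S)-1-hydroxyethyl]oxolan-2-yl]-2,2-dimethyl-1,3-dioxolan-4-yl]but-2-ynoate; 17 3-[4-(methoxymethoxy)phenyl]prop-2-ynoic acid
Product: 18 (1S)-1-[(2S,5R)-5-[(4S,5R)-5-(4-methoxy-4-oxobut-2-yn-1-yl)-2,2-dimethyl-1,3-dioxolan-4-yl]oxolan-2-yl]ethyl 3-[4-(methoxymethoxy)phenyl]prop-2-ynoate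
Conditions: DCC, DMAP (10 mol %), CH2Cl2, 0 °C → rt
Reagents that add atoms: none
Why: Steglich esterification (carbodiimide activation, acyl transfer by DMAP) acylates the only free hydroxyl with retention at C11, and using the alkynoic acid postpones the fragile Z geometry of the coumarate.

Step 12
Reactants: 18 (1S)-1-[(2S,5R)-5-[(4S,5R)-5-(4-methoxy-4-oxobut-2-yn-1-yl)-2,2-dimethyl-1,3-dioxolan-4-yl]oxolan-2-yl]ethyl 3-[4-(methoxymethoxy)phenyl]prop-2-ynoate
Product: 19 (1S)-1-[(2S,5R)-5-[(4S,5R)-5-[(2Z)-4-methoxy-4-oxobut-2-en-1-yl]-2,2-dimethyl-1,3-dioxolan-4-yl]oxolan-2-yl]ethyl (2Z)-3-[4-(methoxymethoxy)phenyl]prop-2-enoate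
Conditions: H2 (1 atm), Pd/CaCO3 poisoned with Pb(OAc)2 (Lindlar catalyst), quinoline, EtOAc, rt, dark
Reagents that add atoms: none
Why: Lindlar semi-hydrogenation adds hydrogen syn to both conjugated alkynes, so the Z-enoate needed for lactonisation and the Z-coumarate should arise together, the poisoned catalyst and quinoline stopping at the alkene stage.

Step 13
Reactants: 19 (1S)-1-[(2S,5R)-5-[(4S,5R)-5-[(2Z)-4-methoxy-4-oxobut-2-en-1-yl]-2,2-dimethyl-1,3-dioxolan-4-yl]oxolan-2-yl]ethyl (2Z)-3-[4-(methoxymethoxy)phenyl]prop-2-enoate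
Product: 21 (1S)-1-[(2S,5R)-5-{(S)-hydroxy[(2R)-6-oxo-3,6-dihydro-2H-pyran-2-yl]methyl}oxolan-2-yl]ethyl (2Z)-3-(4-hydroxyphenyl)prop-2-enoate, via dihydroxy enoate 20 (not isolated)
Conditions: CF3CO2H/H2O/CH2Cl2 (5:1:5), 0 °C → rt, dark
Reagents that add atoms: none
Why: Acid hydrolysis removes the acetonide and the methoxymethyl ether, and the freed C5 hydroxyl lactonises onto the Z methyl ester (six-membered ring favoured over the seven-membered alternative through the C6 hydroxyl), which leaves the C6 hydroxyl free and affects no stereocenter.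

**Compound list**

1 | D-galactal (1,5-anhydro-2-deoxy-D-lyxo-hex-1-enitol) | OC[C@H]1OC=C[C@@H](O)[C@H]1O | starting material
2 | 3,4-O-isopropylidene-D-galactal | C1=C[C@H]2OC(C)(C)O[C@H]2[C@@H](CO)O1 | intermediate
3 | 2-deoxy-3,4-O-isopropylidene-D-lyxo-hexopyranose (anomeric mixture) | OC1C[C@H]2OC(C)(C)O[C@H]2[C@@H](CO)O1 | intermediate
4 | (1R)-1-[(4S,5R)-2,2-dimethyl-5-(prop-2-yn-1-yl)-1,3-dioxolan-4-yl]ethane-1,2-diol | OC[C@@H](O)[C@@H]1OC(C)(C)O[C@@H]1CC#C | intermediate
5 | (2R)-2-[(4S,5R)-2,2-dimethyl-5-(prop-2-yn-1-yl)-1,3-dioxolan-4-yl]-2-hydroxyethyl 4-methylbenzenesulfonate | Cc1ccc(cc1)S(=O)(=O)OC[C@@H](O)[C@@H]1OC(C)(C)O[C@@H]1CC#C | intermediate (not isolated)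
6 | (4R,5R)-2,2-dimethyl-4-[(2R)-oxiran-2-yl]-5-(prop-2-yn-1-yl)-1,3-dioxolane | C1O[C@H]1[C@@H]2OC(C)(C)O[C@@H]2CC#C | intermediate
7 | buta-1,3-diene | C=CC=C | starting material
8 | lithium (1S)-1-[(4S,5R)-2,2-dimethyl-5-(prop-2-yn-1-yl)-1,3-dioxolan-4-yl]-2-iodoethan-1-olate | [Li+].[O-][C@H](CI)[C@@H]1OC(C)(C)O[C@@H]1CC#C | intermediate (not isolated)
9 | (2R,5S)-2-[(4S,5R)-2,2-dimethyl-5-(prop-2-yn-1-yl)-1,3-dioxolan-4-yl]-5-ethenyloxolane (2,5-cis) | C=C[C@@H]1CC[C@H]([C@@H]2OC(C)(C)O[C@@H]2CC#C)O1 | intermediate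
10 | lithium acetylide of 9 | C=C[C@@H]1CC[C@H]([C@@H]2OC(C)(C)O[C@@H]2CC#[C-])O1.[Li+] | intermediate (not isolated)
11 | methyl 4-[(4R,5S)-5-[(2R,5S)-5-ethenyloxolan-2-yl]-2,2-dimethyl-1,3-dioxolan-4-yl]but-2-ynoate | C=C[C@@H]1CC[C@H]([C@@H]2OC(C)(C)O[C@@H]2CC#CC(=O)OC)O1 | intermediate
12 | methyl 4-[(4R,5S)-5-[(2R,5S)-5-acetyloxolan-2-yl]-2,2-dimethyl-1,3-dioxolan-4-yl]but-2-ynoate | CC(=O)[C@@H]1CC[C@H]([C@@H]2OC(C)(C)O[C@@H]2CC#CC(=O)OC)O1 | intermediate
13 | methyl 4-[(4R,5S)-5-[(2R,5S)-5-[(1S)-1-hydroxyethyl]oxolan-2-yl]-2,2-dimethyl-1,3-dioxolan-4-yl]but-2-ynoate | C[C@H](O)[C@@H]1CC[C@H]([C@@H]2OC(C)(C)O[C@@H]2CC#CC(=O)OC)O1 | intermediate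
14 | 4-iodophenol | Oc1ccc(I)cc1 | starting material
15 | 1-iodo-4-(methoxymethoxy)benzene | COCOc1ccc(I)cc1 | intermediate
16 | propiolic acid | C#CC(=O)O | starting material
17 | 3-[4-(methoxymethoxy)phenyl]prop-2-ynoic acid | COCOc1ccc(cc1)C#CC(=O)O | intermediate
18 | (1S)-1-[(2S,5R)-5-[(4S,5R)-5-(4-methoxy-4-oxobut-2-yn-1-yl)-2,2-dimethyl-1,3-dioxolan-4-yl]oxolan-2-yl]ethyl 3-[4-(methoxymethoxy)phenyl]prop-2-ynoate | C[C@H](OC(=O)C#Cc1ccc(OCOC)cc1)[C@@H]1CC[C@H]([C@@H]2OC(C)(C)O[C@@H]2CC#CC(=O)OC)O1 | intermediate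
19 | (1S)-1-[(2S,5R)-5-[(4S,5R)-5-[(2Z)-4-methoxy-4-oxobut-2-en-1-yl]-2,2-dimethyl-1,3-dioxolan-4-yl]oxolan-2-yl]ethyl (2Z)-3-[4-(methoxymethoxy)phenyl]prop-2-enoate | C[C@H](OC(=O)/C=C\c1ccc(OCOC)cc1)[C@@H]1CC[C@H]([C@@H]2OC(C)(C)O[C@@H]2C/C=C\C(=O)OC)O1 | intermediate
20 | methyl (2Z,5R,6R)-5,6-dihydroxy-6-[(2R,5S)-5-[(1S)-1-{[(2Z)-3-(4-hydroxyphenyl)prop-2-enoyl]oxy}ethyl]oxolan-2-yl]hex-2-enoate | C[C@H](OC(=O)/C=C\c1ccc(O)cc1)[C@@H]1CC[C@H]([C@H](O)[C@H](O)C/C=C\C(=O)OC)O1 | intermediate (not isolated)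
21 | (1S)-1-[(2S,5R)-5-{(S)-hydroxy[(2R)-6-oxo-3,6-dihydro-2H-pyran-2-yl]methyl}oxolan-2-yl]ethyl (2Z)-3-(4-hydroxyphenyl)prop-2-enoate | C[C@H](OC(=O)/C=C\c1ccc(O)cc1)[C@@H]1CC[C@H]([C@H](O)[C@H]2CC=CC(=O)O2)O1 | target

**Count and risks**

Total step count: 13. Longest linear sequence: 11 steps (steps 1–8 and 11–13); steps 9 and 10 make the side-chain acid.

Steps most likely to fail:

1. Step 5 (proposed new method). The epoxide–iodide shuttle may turn over too slowly. The C8 radical may be diverted into cyclisation onto the pendant alkyne or, after capture by palladium, into beta-hydride elimination. The diene may be consumed by palladium-catalysed telomerisation with the alkoxide. Ring closure may show poor facial control, giving a cis/trans mixture at C10.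
   Fallback, known chemistry only, setting out from 6 and returning at 13 (it replaces steps 5–8): (S)-but-3-yn-2-ol is silylated (TBSCl, imidazole) to (S)-tert-butyl(but-3-yn-2-yloxy)dimethylsilane F1. Its lithium acetylide (n-BuLi, BF3·OEt2, THF, −78 °C) should open epoxide 6 at C8 to the homopropargylic alcohol F2, which already holds C9–C12 and the C11 stereocenter. Ph3PAuCl/AgOTf (monovalent gold, CH2Cl2, rt) should induce 5-endo-dig cycloisomerisation to the dihydrofuran F3. Ionic hydrogenation (Et3SiH, CF3CO2H, CH2Cl2, −78 °C) protonates C9 and delivers hydride to the C10 oxocarbenium ion anti to the C7 substituent, which should give the 2,5-cis oxolane silyl ether F4. Acetylide carboxylation (n-BuLi, ClCO2Me) gives the ynoate silyl ether F5, and Bu4NF buffered with AcOH frees the carbinol, which is compound 13.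

2. Step 7. Oxypalladation of the allylic ether may go with the wrong regiochemistry and give the aldehyde, the catalyst may be inhibited by the alkyne, or the stereocenter next to the new ketone may epimerise.
   Fallback, setting out from 11 and returning at 13 (it replaces steps 7 and 8): ozonolysis (O3, CH2Cl2, −78 °C; Me2S) cleaves only the vinyl group to give the oxolane aldehyde F6. Chelation-controlled addition of MeMgBr in the presence of MgBr2·OEt2 (CH2Cl2, −78 °C, Cram chelate through the ring oxygen) should then give the threo carbinol 13 directly, the stereocenter being set by the substrate instead of by a chiral reagent.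

3. Step 12. Two alkynes of different reactivity must both stop at the alkene, so over-reduction of one or incomplete reduction of the other is possible, as is partial loss of Z geometry at the aryl-conjugated alkene.
   Fallback, setting out from 13 and returning at 19: Lindlar semi-hydrogenation of the single ynoate of 13 gives the Z-enoate alcohol F7. The coumarate then arrives with its geometry fixed by olefination: Still–Gennari reaction of commercial 4-(methoxymethoxy)benzaldehyde (methyl bis(2,2,2-trifluoroethyl)phosphonoacetate, KN(SiMe3)2, 18-crown-6, THF, −78 °C) gives the methyl Z-cinnamate F8, LiOH (THF/H2O) gives the Z acid F9, and Steglich esterification of F7 with F9 (DCC, DMAP, 0 °C, dark) gives 19.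

Further compounds
F1 | step 5 | (S)-tert-butyl(but-3-yn-2-yloxy)dimethylsilane | C[C@H](O[Si](C)(C)C(C)(C)C)C#C
F2 | step 5 | (1R,5S)-5-{[tert-butyl(dimethyl)silyl]oxy}-1-[(4S,5R)-2,2-dimethyl-5-(prop-2-yn-1-yl)-1,3-dioxolan-4-yl]hex-3-yn-1-ol | O[C@H](CC#C[C@H](C)O[Si](C)(C)C(C)(C)C)[C@@H]1OC(C)(C)O[C@@H]1CC#C
F3 | step 5 | tert-butyl{(1S)-1-[(5R)-5-[(4S,5R)-2,2-dimethyl-5-(prop-2-yn-1-yl)-1,3-dioxolan-4-yl]-4,5-dihydrofuran-2-yl]ethoxy}dimethylsilane | C[C@H](O[Si](C)(C)C(C)(C)C)C1=CC[C@H]([C@@H]2OC(C)(C)O[C@@H]2CC#C)O1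
F4 | step 5 | tert-butyl{(1S)-1-[(2S,5R)-5-[(4S,5R)-2,2-dimethyl-5-(prop-2-yn-1-yl)-1,3-dioxolan-4-yl]oxolan-2-yl]ethoxy}dimethylsilane | C[C@H](O[Si](C)(C)C(C)(C)C)[C@@H]1CC[C@H]([C@@H]2OC(C)(C)O[C@@H]2CC#C)O1
F5 | step 5 | methyl 4-[(4R,5S)-5-[(2R,5S)-5-[(1S)-1-{[tert-butyl(dimethyl)silyl]oxy}ethyl]oxolan-2-yl]-2,2-dimethyl-1,3-dioxolan-4-yl]but-2-ynoate | C[C@H](O[Si](C)(C)C(C)(C)C)[C@@H]1CC[C@H]([C@@H]2OC(C)(C)O[C@@H]2CC#CC(=O)OC)O1
F6 | step 7 | methyl 4-[(4R,5S)-5-[(2R,5S)-5-formyloxolan-2-yl]-2,2-dimethyl-1,3-dioxolan-4-yl]but-2-ynoate | O=C[C@@H]1CC[C@H]([C@@H]2OC(C)(C)O[C@@H]2CC#CC(=O)OC)O1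
F7 | step 12 | methyl (2Z)-4-[(4R,5S)-5-[(2R,5S)-5-[(1S)-1-hydroxyethyl]oxolan-2-yl]-2,2-dimethyl-1,3-dioxolan-4-yl]but-2-enoate | C[C@H](O)[C@@H]1CC[C@H]([C@@H]2OC(C)(C)O[C@@H]2C/C=C\C(=O)OC)O1
F8 | step 12 | methyl (2Z)-3-[4-(methoxymethoxy)phenyl]prop-2-enoate | COCOc1ccc(cc1)/C=C\C(=O)OC
F9 | step 12 | (2Z)-3-[4-(methoxymethoxy)phenyl]prop-2-enoic acid | COCOc1ccc(cc1)/C=C\C(=O)O
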